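**Plan**

- Numbering used throughout: ring A is C1 (angelate carbinol), C2=C3 (methyl on C3), C4 (acetate carbinol), C5 (CH2), C6 (CH); the side chain is C7 (methyl-bearing CH), C8, C9 (acetate carbinol), C10=C11.
- Retrosynthesis first cuts the three ester C–O bonds, then takes C1–OH back to a C1 ketone, removes the C3–CH3 bond with a 1,3-oxygen shift back to a C3 ketone with C1=C2, and removes the C4–O bond.
- The enabling feature is that C6 is alpha to C1 while C2–C5 form a four-carbon enone unit: cutting C1=C2 and C5–C6 of ring A leaves aldehyde 7 (C1, C6–C11) and but-3-en-2-one 8 (C2–C5).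
- Aldehyde 7 is cut at C9–C10 and C9–H, back to the half ester 1 of (R)-3-methylglutaric acid and the isobutenyl Grignard reagent 2.
- Forward: the chain is assembled in steps 1–4, ring A closes once in step 5, and steps 6–13 bring in the C4 oxygen, the C3 methyl with oxygen transposition to C1, the C1 carbinol and the three esters.
- Stereochemistry: C7 from the chiral pool, C9 from an oxazaborolidine-catalysed reduction, C6 from the prolinol ether catalyst, C4 and C1 from substrate control by the C6 side chain.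

Key step: step 5

Assumption: compound 14 is carried as a mixture of epimers at the new tertiary carbinol (C3), which is immaterial because C3 becomes trigonal in step 9. TBS = tert-butyldimethylsilyl.

Step 1
Reactants: 1 (3R)-5-methoxy-3-methyl-5-oxopentanoic acid (methyl hydrogen (R)-3-methylglutarate); 2 (2-methylprop-1-en-1-yl)magnesium bromide
Product: 4 methyl (3R)-3,7-dimethyl-5-oxooct-6-enoate, via acid chloride 3 (not isolated)
Conditions: (COCl)2, DMF (cat.), CH2Cl2, 0 °C to rt; evaporate; then 2, CuI (5 mol %), THF, −78 °C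
Reagents that add atoms: none
Why: Acid chloride formation followed by copper-catalysed acylation of a Grignard reagent (ketone synthesis from an acyl chloride) is selective for the acyl chloride over the methyl ester at −78 °C, and C7, being beta to both carbonyl groups, cannot epimerise.

Step 2
Reactants: 4 methyl (3R)-3,7-dimethyl-5-oxooct-6-enoate
Product: 5 methyl (3R,5R)-5-hydroxy-3,7-dimethyloct-6-enoate
Conditions: (S)-1-methyl-3,3-diphenyltetrahydro-1H,3H-pyrrolo[1,2-c][1,3,2]oxazaborole [(S)-Me-CBS] (20 mol %), BH3·SMe2, THF, −30 °C; MeOH quench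
Reagents that add atoms: none
Why: In this Corey–Bakshi–Shibata reduction the (S)-oxazaborolidine binds the enone with the alkenyl group as the large substituent and should deliver hydride to the face that gives the (R)-allylic alcohol at C9, under reagent control because C7 is remote, while the ester is inert to borane at this temperature.

Step 3
Reactants: 5 methyl (3R,5R)-5-hydroxy-3,7-dimethyloct-6-enoate
Product: 6 methyl (3R,5R)-5-(TBSO)-3,7-dimethyloct-6-enoate
Conditions: TBSCl, imidazole, DMF, 0 °C to rt (crude 5 used at once)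
Reagents that add atoms: tert-butyldimethylsilyl chloride, CC(C)(C)[Si](C)(C)Cl
Why: Corey silylation of the secondary allylic alcohol forestalls delta-lactonisation of the hydroxy ester and installs an ether that should withstand hydride, hydroxide, amide base, MeLi and the chromium oxidant used later.

Step 4
Reactants: 6 methyl (3R,5R)-5-(TBSO)-3,7-dimethyloct-6-enoate
Product: 7 (3R,5R)-5-(TBSO)-3,7-dimethyloct-6-enal
Conditions: iBu2AlH (1.1 equiv), CH2Cl2, −78 °C; aq. potassium sodium tartrate
Reagents that add atoms: none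
Why: Partial reduction of a methyl ester with iBu2AlH at −78 °C stops at the tetrahedral aluminium hemiacetal, which releases the aldehyde only on work-up.

Step 5
Reactants: 7 (3R,5R)-5-(TBSO)-3,7-dimethyloct-6-enal; 8 but-3-en-2-one
Product: 11 (4S)-4-[(2R,4R)-4-(TBSO)-6-methylhept-5-en-2-yl]cyclohex-2-en-1-one, via keto aldehyde 9 (not isolated), via aldol 10 (not isolated)
Conditions: 8 (1.5 equiv), (S)-2-[diphenyl(trimethylsilyloxy)methyl]pyrrolidine (10 mol %), ethyl 3,4-dihydroxybenzoate (20 mol %), neat, 4 °C; evaporate excess 8; then 0.1 M aq. KOH, nBu4NOH (cat.), Et2O/THF, reflux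
Reagents that add atoms: none
Why: The amine condenses with 7 to the anti E-enamine, whose C6 adds to the terminal carbon of 8 (Michael addition, forming C5–C6); hydrolysis releases keto aldehyde 9, and hydroxide then forms the methyl-ketone enolate, whose C2 attacks the C1 aldehyde to give aldol 10, which loses water by E1cB elimination to the C1=C2 enone 11. The closest known reaction type is the diarylprolinol ether-catalysed Michael addition of aldehydes to vinyl ketones followed by base-mediated aldol condensation, which is established for beta-branched aldehydes of the citronellal type. Ring A closes in a 6-(enolendo)-exo-trig aldol, the only cyclisation open to 9 because the other enolate and carbonyl pairings would give four-membered rings. The new C6 centre is set by the catalyst: the diphenyl(silyloxy)methyl group of the (S)-pyrrolidine shields one enamine face, so 8 should approach from the other and give (S)-C6. The step needs catalyst control over the adjacent C7 centre and retention of C6 through the basic closure; the first rests on the shielding group outweighing the bias of a beta-methyl branch, the second on dilute biphasic hydroxide and on C6 ending gamma to the ketone once the ring has closed.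

Step 6
Reactants: 11 (4S)-4-[(2R,4R)-4-(TBSO)-6-methylhept-5-en-2-yl]cyclohex-2-en-1-one
Product: 12 (4S,6R)-6-hydroxy-4-[(2R,4R)-4-(TBSO)-6-methylhept-5-en-2-yl]cyclohex-2-en-1-one
Conditions: KN(SiMe3)2, THF, −78 °C; then 2-(benzenesulfonyl)-3-phenyloxaziridine, −78 °C; AcOH quench
Reagents that add atoms: 2-(benzenesulfonyl)-3-phenyloxaziridine (Davis oxaziridine), O=S(=O)(c1ccccc1)N1OC1c1ccccc1
Why: In this Davis enolate hydroxylation, kinetic deprotonation at C4 gives the cross-conjugated dienolate and oxygen transfer should take place axially on the face opposite the pseudoequatorial C6 side chain, setting (R)-C4 trans to C6, while the oxaziridine, unlike a peracid, leaves the C10=C11 alkene alone.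

Step 7
Reactants: 12 (4S,6R)-6-hydroxy-4-[(2R,4R)-4-(TBSO)-6-methylhept-5-en-2-yl]cyclohex-2-en-1-one
Product: 13 (4S,6R)-6-(TBSO)-4-[(2R,4R)-4-(TBSO)-6-methylhept-5-en-2-yl]cyclohex-2-en-1-one
Conditions: TBSCl, imidazole, 4-(dimethylamino)pyridine (cat.), DMF, rt
Reagents that add atoms: tert-butyldimethylsilyl chloride, CC(C)(C)[Si](C)(C)Cl
Why: Corey silylation of the alpha-ketol under weakly basic conditions should not epimerise C4 and masks the C4 hydroxyl for the MeLi addition and the chromium oxidation with a group that later falls together with the C9 ether.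

Step 8
Reactants: 13 (4S,6R)-6-(TBSO)-4-[(2R,4R)-4-(TBSO)-6-methylhept-5-en-2-yl]cyclohex-2-en-1-one
Product: 14 (4S,6R)-6-(TBSO)-1-methyl-4-[(2R,4R)-4-(TBSO)-6-methylhept-5-en-2-yl]cyclohex-2-en-1-ol (mixture of C1 epimers)
Conditions: MeLi, Et2O/THF, −78 °C; H2O quench at −78 °C
Reagents that add atoms: methyllithium, [Li]C
Why: 1,2-Addition of methyllithium to the enone carbonyl brings in the C3 methyl group, and the cold quench limits silyl migration from the neighbouring C4 oxygen to the new alkoxide.

Step 9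
Reactants: 14 (4S,6R)-6-(TBSO)-1-methyl-4-[(2R,4R)-4-(TBSO)-6-methylhept-5-en-2-yl]cyclohex-2-en-1-ol
Product: 15 (4R,6S)-4-(TBSO)-3-methyl-6-[(2R,4R)-4-(TBSO)-6-methylhept-5-en-2-yl]cyclohex-2-en-1-one
Conditions: [C5H5NH][CrO3Cl] (pyridinium chlorochromate), 4 Å molecular sieves, CH2Cl2, rt
Reagents that add atoms: none
Why: In this Dauben–Babler oxidative 1,3-transposition the tertiary allylic chromate ester rearranges by a [3,3]-sigmatropic shift to the C1 chromate, which is oxidised to the C1 ketone with the C2=C3 double bond now carrying the methyl group, C4 and C6 not taking part.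

Step 10
Reactants: 15 (4R,6S)-4-(TBSO)-3-methyl-6-[(2R,4R)-4-(TBSO)-6-methylhept-5-en-2-yl]cyclohex-2-en-1-one
Product: 16 (1S,4R,6S)-4-(TBSO)-3-methyl-6-[(2R,4R)-4-(TBSO)-6-methylhept-5-en-2-yl]cyclohex-2-en-1-ol
Conditions: NaBH4, CeCl3·7H2O, MeOH, −78 °C
Reagents that add atoms: none
Why: Luche reduction gives 1,2-reduction only, and with the C6 chain pseudoequatorial and the C4 silyloxy group pseudoaxial (away from the C3 methyl) axial hydride attack on the face opposite that silyloxy group should give the equatorial (S)-C1 alcohol, trans to the C6 chain and cis to the C4 oxygen.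

Step 11
Reactants: 16 (1S,4R,6S)-4-(TBSO)-3-methyl-6-[(2R,4R)-4-(TBSO)-6-methylhept-5-en-2-yl]cyclohex-2-en-1-ol; 17 angelic acid, (2Z)-2-methylbut-2-enoic acid
Product: 19 (1S,4R,6S)-4-(TBSO)-6-[(2R,4R)-4-(TBSO)-6-methylhept-5-en-2-yl]-3-methylcyclohex-2-en-1-yl (2Z)-2-methylbut-2-enoate, via mixed anhydride 18 (not isolated)
Conditions: 17, 2,4,6-trichlorobenzoyl chloride, Et3N, toluene, rt; then 16, toluene, 75 °C
Reagents that add atoms: none
Why: Yamaguchi-type esterification through the 2,4,6-trichlorobenzoyl mixed anhydride, run without a nucleophilic catalyst, is the established way to acylate hindered alcohols with angelic acid with retention at C1 and without Z to E isomerisation to the tiglate.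

Step 12
Reactants: 19 (1S,4R,6S)-4-(TBSO)-6-[(2R,4R)-4-(TBSO)-6-methylhept-5-en-2-yl]-3-methylcyclohex-2-en-1-yl (2Z)-2-methylbut-2-enoate
Product: 20 (1S,4R,6S)-4-hydroxy-6-[(2R,4R)-4-hydroxy-6-methylhept-5-en-2-yl]-3-methylcyclohex-2-en-1-yl (2Z)-2-methylbut-2-enoate
Conditions: HF·pyridine, pyridine, THF, 0 °C to rt
Reagents that add atoms: none
Why: Fluoride-mediated desilylation buffered with pyridine should remove both secondary TBS ethers without acyl migration, angelate isomerisation or ionisation of the allylic alcohols.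

Step 13
Reactants: 20 (1S,4R,6S)-4-hydroxy-6-[(2R,4R)-4-hydroxy-6-methylhept-5-en-2-yl]-3-methylcyclohex-2-en-1-yl (2Z)-2-methylbut-2-enoate
Product: 21 (1S,4R,6S)-4-acetoxy-6-[(2R,4R)-4-acetoxy-6-methylhept-5-en-2-yl]-3-methylcyclohex-2-en-1-yl (2Z)-2-methylbut-2-enoate (CNP0417294.1)
Conditions: Ac2O, pyridine, 4-(dimethylamino)pyridine (cat.), CH2Cl2, rt
Reagents that add atoms: acetic anhydride, CC(=O)OC(C)=O
Why: Acetylation of the two secondary alcohols under nucleophilic catalysis completes the target, the angelate being stable to these conditions at room temperature.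

**Compound list**

1 | (3R)-5-methoxy-3-methyl-5-oxopentanoic acid | COC(=O)C[C@H](C)CC(O)=O | starting material
2 | (2-methylprop-1-en-1-yl)magnesium bromide | CC(C)=C[Mg]Br | starting material
3 | methyl (3S)-5-chloro-3-methyl-5-oxopentanoate | COC(=O)C[C@H](C)CC(Cl)=O | intermediate
4 | methyl (3R)-3,7-dimethyl-5-oxooct-6-enoate | COC(=O)C[C@H](C)CC(=O)C=C(C)C | intermediate
5 | methyl (3R,5R)-5-hydroxy-3,7-dimethyloct-6-enoate | COC(=O)C[C@H](C)C[C@H](C=C(C)C)O | intermediate
6 | methyl (3R,5R)-5-[(tert-butyldimethylsilyl)oxy]-3,7-dimethyloct-6-enoate | COC(=O)C[C@H](C)C[C@H](C=C(C)C)O[Si](C)(C)C(C)(C)C | intermediate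
7 | (3R,5R)-5-[(tert-butyldimethylsilyl)oxy]-3,7-dimethyloct-6-enal | O=CC[C@H](C)C[C@H](C=C(C)C)O[Si](C)(C)C(C)(C)C | intermediate
8 | but-3-en-2-one | CC(=O)C=C | starting material
9 | (2S)-2-[(2R,4R)-4-[(tert-butyldimethylsilyl)oxy]-6-methylhept-5-en-2-yl]-5-oxohexanal | CC(=O)CC[C@H](C=O)[C@H](C)C[C@H](C=C(C)C)O[Si](C)(C)C(C)(C)C | intermediate
10 | (4S)-4-[(2R,4R)-4-[(tert-butyldimethylsilyl)oxy]-6-methylhept-5-en-2-yl]-3-hydroxycyclohexan-1-one (C3 epimers) | O=C1CC(O)[C@@H](CC1)[C@H](C)C[C@H](C=C(C)C)O[Si](C)(C)C(C)(C)C | intermediate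
11 | (4S)-4-[(2R,4R)-4-[(tert-butyldimethylsilyl)oxy]-6-methylhept-5-en-2-yl]cyclohex-2-en-1-one | O=C1C=C[C@@H](CC1)[C@H](C)C[C@H](C=C(C)C)O[Si](C)(C)C(C)(C)C | intermediate
12 | (4S,6R)-6-hydroxy-4-[(2R,4R)-4-[(tert-butyldimethylsilyl)oxy]-6-methylhept-5-en-2-yl]cyclohex-2-en-1-one | O=C1C=C[C@@H](C[C@H]1O)[C@H](C)C[C@H](C=C(C)C)O[Si](C)(C)C(C)(C)C | intermediate
13 | (4S,6R)-6-[(tert-butyldimethylsilyl)oxy]-4-[(2R,4R)-4-[(tert-butyldimethylsilyl)oxy]-6-methylhept-5-en-2-yl]cyclohex-2-en-1-one | O=C1C=C[C@@H](C[C@H]1O[Si](C)(C)C(C)(C)C)[C@H](C)C[C@H](C=C(C)C)O[Si](C)(C)C(C)(C)C | intermediate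
14 | (4S,6R)-6-[(tert-butyldimethylsilyl)oxy]-1-methyl-4-[(2R,4R)-4-[(tert-butyldimethylsilyl)oxy]-6-methylhept-5-en-2-yl]cyclohex-2-en-1-ol (C1 epimers) | CC1(O)C=C[C@@H](C[C@H]1O[Si](C)(C)C(C)(C)C)[C@H](C)C[C@H](C=C(C)C)O[Si](C)(C)C(C)(C)C | intermediate
15 | (4R,6S)-4-[(tert-butyldimethylsilyl)oxy]-3-methyl-6-[(2R,4R)-4-[(tert-butyldimethylsilyl)oxy]-6-methylhept-5-en-2-yl]cyclohex-2-en-1-one | O=C1C=C(C)[C@H](O[Si](C)(C)C(C)(C)C)C[C@H]1[C@H](C)C[C@H](C=C(C)C)O[Si](C)(C)C(C)(C)C | intermediate
16 | (1S,4R,6S)-4-[(tert-butyldimethylsilyl)oxy]-3-methyl-6-[(2R,4R)-4-[(tert-butyldimethylsilyl)oxy]-6-methylhept-5-en-2-yl]cyclohex-2-en-1-ol | O[C@@H]1C=C(C)[C@H](O[Si](C)(C)C(C)(C)C)C[C@H]1[C@H](C)C[C@H](C=C(C)C)O[Si](C)(C)C(C)(C)C | intermediate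
17 | angelic acid, (2Z)-2-methylbut-2-enoic acid | C/C=C(/C)C(O)=O | starting material
18 | (2Z)-2-methylbut-2-enoic 2,4,6-trichlorobenzoic anhydride | C/C=C(/C)C(=O)OC(=O)c1c(Cl)cc(Cl)cc1Cl | intermediate
19 | (1S,4R,6S)-4-[(tert-butyldimethylsilyl)oxy]-6-[(2R,4R)-4-[(tert-butyldimethylsilyl)oxy]-6-methylhept-5-en-2-yl]-3-methylcyclohex-2-en-1-yl (2Z)-2-methylbut-2-enoate | C/C=C(/C)C(=O)O[C@@H]1C=C(C)[C@H](O[Si](C)(C)C(C)(C)C)C[C@H]1[C@H](C)C[C@H](C=C(C)C)O[Si](C)(C)C(C)(C)C | intermediate
20 | (1S,4R,6S)-4-hydroxy-6-[(2R,4R)-4-hydroxy-6-methylhept-5-en-2-yl]-3-methylcyclohex-2-en-1-yl (2Z)-2-methylbut-2-enoate | C/C=C(/C)C(=O)O[C@@H]1C=C(C)[C@H](O)C[C@H]1[C@H](C)C[C@H](C=C(C)C)O | intermediate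
21 | (1S,4R,6S)-4-acetoxy-6-[(2R,4R)-4-acetoxy-6-methylhept-5-en-2-yl]-3-methylcyclohex-2-en-1-yl (2Z)-2-methylbut-2-enoate | C/C=C(/C)C(=O)O[C@@H]1C=C(C)[C@H](OC(C)=O)C[C@H]1[C@H](C)C[C@H](C=C(C)C)OC(C)=O | target

**Step count and risks**

Total step count: 13. Longest linear sequence: 13 steps (1 to 21).

Steps most likely to fail:

Step 6. Oxygen transfer to the dienolate may discriminate poorly between the two faces, or the enolate may add to the sulfonimine that the oxidant leaves behind, so that too little of the trans ketol is obtained. The fallback makes the oxygenation stereoconvergent. It sets out from 11, which is hydroxylated as in step 6; the unwanted C4-epimeric ketol F1 is separated and treated with 4-nitrobenzoic acid, PPh3 and diisopropyl azodicarboxylate in THF at 0 °C. This Mitsunobu inversion, which is favoured at a carbinol next to a carbonyl group, gives the inverted 4-nitrobenzoate F2. Methanolysis of F2 with K2CO3 in MeOH at 0 °C comes back to the route at 12.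

Step 9. The sigmatropic shift of the chromate ester may be slow beside the bulky C4 silyl ether, so that dehydration to dienes or loss of a silyl group under the mildly acidic oxidant competes. The fallback separates isomerisation from oxidation. It sets out from 14, which with catalytic O3ReOSiPh3 in Et2O at −50 °C should undergo a 1,3-hydroxyl transposition to the transposed allylic alcohol F3 as a mixture of C1 epimers. Oxidation of F3 with MnO2 in CH2Cl2 at rt comes back to the route at 15.

Step 11. Acylation of the hindered C1 alcohol may be sluggish, and prolonged heating may isomerise the angelate to the tiglate. The fallback builds the Z double bond on an ester that is already in place. It sets out from 16, which is esterified with 2-[bis(2,2,2-trifluoroethoxy)phosphoryl]propanoic acid (N,N'-dicyclohexylcarbodiimide, 4-(dimethylamino)pyridine, CH2Cl2, rt) to the phosphonopropanoate ester F4. A Still–Gennari olefination of F4 (KN(SiMe3)2, 18-crown-6, THF, −78 °C; acetaldehyde) should give the Z-configured 2-methylbut-2-enoate and comes back to the route at 19.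

Further compounds
F1 | step 6 | (4S,6S)-6-hydroxy-4-[(2R,4R)-4-[(tert-butyldimethylsilyl)oxy]-6-methylhept-5-en-2-yl]cyclohex-2-en-1-one | O=C1C=C[C@@H](C[C@@H]1O)[C@H](C)C[C@H](C=C(C)C)O[Si](C)(C)C(C)(C)C
F2 | step 6 | (1R,5S)-5-[(2R,4R)-4-[(tert-butyldimethylsilyl)oxy]-6-methylhept-5-en-2-yl]-2-oxocyclohex-3-en-1-yl 4-nitrobenzoate | O=C1C=C[C@@H](C[C@H]1OC(=O)c1ccc(cc1)[N+](=O)[O-])[C@H](C)C[C@H](C=C(C)C)O[Si](C)(C)C(C)(C)C
F3 | step 9 | (4R,6S)-4-[(tert-butyldimethylsilyl)oxy]-3-methyl-6-[(2R,4R)-4-[(tert-butyldimethylsilyl)oxy]-6-methylhept-5-en-2-yl]cyclohex-2-en-1-ol (C1 epimers) | OC1C=C(C)[C@H](O[Si](C)(C)C(C)(C)C)C[C@H]1[C@H](C)C[C@H](C=C(C)C)O[Si](C)(C)C(C)(C)C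
F4 | step 11 | (1S,4R,6S)-4-[(tert-butyldimethylsilyl)oxy]-6-[(2R,4R)-4-[(tert-butyldimethylsilyl)oxy]-6-methylhept-5-en-2-yl]-3-methylcyclohex-2-en-1-yl 2-[bis(2,2,2-trifluoroethoxy)phosphoryl]propanoate (epimers at the phosphonate carbon) | CC(C(=O)O[C@@H]1C=C(C)[C@H](O[Si](C)(C)C(C)(C)C)C[C@H]1[C@H](C)C[C@H](C=C(C)C)O[Si](C)(C)C(C)(C)C)P(=O)(OCC(F)(F)F)OCC(F)(F)F
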